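**Retrosynthetic overview**

1. The target is a depside. After removal of the ring B benzyl ester and of a dioxolane on the side-chain ketone, the aryl ester bond between the ring A carboxyl carbon and the oxygen on C4 of ring B is cut, giving ring A acid 16 and ring B phenol 22.
2. Feature: ring A is a benzoate with oxygens on C2 and C4 and the 2-oxoheptyl arm on C6. Its carboxyl carbon, the six ring carbons and the arm form one linear chain oxygenated on every second carbon (a 3,5,7,9-tetraoxo acid), so ring A is cut at the C1–C6 ring bond (chain C2–C7) back to benzyl 3,5,7-triketo ester 12, with the C9 ketone masked as a dioxolane.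
3. Ester 12 comes from acylketene 11, released from diketo-dioxinone 9 and trapped by benzyl alcohol. Compound 9 is assembled by two Claisen-type acylations: dioxinone 4 with acetyl chloride, then the keto-dioxinone dianion with Weinreb amide 3 (from ethyl 3-oxooctanoate).
4. Ring B phenol 22 comes from olivetol by carboxylation, benzyl ester formation and MOM-controlled methylation of the chelated hydroxyl.
5. Ring order: ring B is taken aromatic from olivetol; ring A is the only ring built (step 5).

Key step: step 5

Remark: the target has no stereocenter. Aldol adduct 13 and fallback alcohol F3 carry transient stereocenters that are formed without control and removed later, so their SMILES carry no stereodescriptors.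

**Route**

Step 1
Reactants: 1 ethyl 3-oxooctanoate
Product: 2 ethyl 2-(2-pentyl-1,3-dioxolan-2-yl)acetate
Conditions: ethylene glycol, TsOH·H2O (cat.), PhMe, reflux, Dean–Stark
Reagents that add atoms: ethylene glycol, OCCO
Why: Acid-catalysed ketalisation with azeotropic removal of water protects the ketone of the β-keto ester, while the ester carbonyl does not ketalise.

Step 2
Reactants: 2 ethyl 2-(2-pentyl-1,3-dioxolan-2-yl)acetate
Product: 3 N-methoxy-N-methyl-2-(2-pentyl-1,3-dioxolan-2-yl)acetamide
Conditions: MeNHOMe·HCl, iPrMgCl, THF, −20 to 0 °C; aq. NH4Cl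
Reagents that add atoms: N,O-dimethylhydroxylamine hydrochloride, CNOC.Cl
Why: Direct aminolysis of the ester by the chloromagnesium amide of N,O-dimethylhydroxylamine (Weinreb amide synthesis) runs under basic conditions that leave the dioxolane intact.

Step 3
Reactants: 4 2,2,6-trimethyl-4H-1,3-dioxin-4-one; 5 acetyl chloride
Product: 7 2,2-dimethyl-6-(2-oxopropyl)-4H-1,3-dioxin-4-one, via lithium dienolate 6 (not isolated)
Conditions: LiN(SiMe3)2, THF, −78 °C; then AcCl (0.5 equiv relative to 4), −78 °C; aq. HCl work-up
Reagents that add atoms: none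
Why: Vinylogous deprotonation of the C6 methyl group gives dienolate 6, which undergoes Claisen-type C-acylation at its γ-carbon with acetyl chloride; the dienolate is used in twofold excess because the product is more acidic than 4.

Step 4
Reactants: 7 2,2-dimethyl-6-(2-oxopropyl)-4H-1,3-dioxin-4-one; 3 N-methoxy-N-methyl-2-(2-pentyl-1,3-dioxolan-2-yl)acetamide
Product: 9 2,2-dimethyl-6-[2,4-dioxo-5-(2-pentyl-1,3-dioxolan-2-yl)pentyl]-4H-1,3-dioxin-4-one, via dilithium dianion 8 (not isolated)
Conditions: LiN(iPr)2 (2.1 equiv), THF, −78 °C; then 3, −78 to −30 °C; then AcOH, −78 °C to rt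
Reagents that add atoms: none
Why: Double deprotonation gives a Weiler-type dianion that reacts at its last-formed terminal carbon, and acylation by the Weinreb amide stops at the chelated tetrahedral adduct, so the β-diketone is released only on work-up.

Step 5
Reactants: 9 2,2-dimethyl-6-[2,4-dioxo-5-(2-pentyl-1,3-dioxolan-2-yl)pentyl]-4H-1,3-dioxin-4-one; 10 benzyl alcohol
Product: 14 benzyl 2,4-dihydroxy-6-[(2-pentyl-1,3-dioxolan-2-yl)methyl]benzoate, via acylketene 11 (not isolated), via benzyl triketo ester 12 (not isolated), via aldol adduct 13 (not isolated)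
Conditions: BnOH (3 equiv), PhMe, 110 °C; then Cs2CO3, iPrOH/CH2Cl2, rt; then AcOH, rt to 40 °C
Reagents that add atoms: none
Why: Heating 9 triggers a retro-hetero-Diels–Alder loss of acetone to acylketene 11, which benzyl alcohol captures at the ketene carbon to give the 3,5,7-triketo ester 12 with the C9 carbonyl still locked as the dioxolane. The closest known reaction type is the thermolysis of diketo-dioxinones with alcohol trapping followed by base-mediated aldol aromatisation, the modern form of the classical cyclisation of 3,5,7-triketo esters to resorcylates. With Cs2CO3 the doubly activated C2 carbanion adds to the C7 ketone in a 6-(enolexo)-exo-trig aldol closure to adduct 13, and loss of water with enolisation of the C3 and C5 carbonyls gives aromatic ring A, the new ring bond joining the ester-bearing carbon to the carbon that bears the side chain. No stereocenter remains, because the two sp3 centers of 13 form without control and are erased on aromatisation. The step needs the C2-to-C7 aldol to win over Claisen closure of C6 onto the ester and over 4-hydroxy-2-pyranone formation: excess benzyl alcohol intercepts the ketene before the C5 enol oxygen can, the mild carbonate base favours the aldol pathway, and the dioxolane removes C9 as an electrophile so that only one six-membered aldol is open to a doubly activated carbon. The dioxolane should be inert to the neutral thermolysis and to carbonate, and the acetic acid used to complete dehydration is mild enough to leave it in place.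

Step 6
Reactants: 14 benzyl 2,4-dihydroxy-6-[(2-pentyl-1,3-dioxolan-2-yl)methyl]benzoate
Product: 15 benzyl 2,4-dimethoxy-6-[(2-pentyl-1,3-dioxolan-2-yl)methyl]benzoate
Conditions: MeI (excess), K2CO3, DMF, 40 °C
Reagents that add atoms: iodomethane, CI
Why: Williamson O-methylation of both phenols under carbonate base, with excess MeI and gentle warming for the chelated C2 hydroxyl; ester and ketal are stable to base.

Step 7
Reactants: 15 benzyl 2,4-dimethoxy-6-[(2-pentyl-1,3-dioxolan-2-yl)methyl]benzoate
Product: 16 2,4-dimethoxy-6-[(2-pentyl-1,3-dioxolan-2-yl)methyl]benzoic acid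
Conditions: H2 (1 atm), 10% Pd/C, EtOAc, rt
Reagents that add atoms: none
Why: Catalytic hydrogenolysis of the benzyl ester is neutral, so the dioxolane and aryl methyl ethers are untouched; the acid is used at once so that it does not open its own neighbouring ketal.

Step 8
Reactants: 17 olivetol (5-pentylbenzene-1,3-diol)
Product: 18 2,4-dihydroxy-6-pentylbenzoic acid (olivetolic acid)
Conditions: MeOMgOCO2Me (2 M in DMF), 120 °C; then cold aq. HCl
Reagents that add atoms: methoxymagnesium methyl carbonate, CO[Mg]OC(=O)OC
Why: Chelation-assisted carboxylation of a resorcinol with methoxymagnesium methyl carbonate (a Kolbe–Schmitt-type ortho-carboxylation) should place the carboxyl ortho to one hydroxyl and para to the other, next to the pentyl chain.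

Step 9
Reactants: 18 2,4-dihydroxy-6-pentylbenzoic acid
Product: 19 benzyl 2,4-dihydroxy-6-pentylbenzoate
Conditions: BnBr, KHCO3, DMF, rt
Reagents that add atoms: benzyl bromide, BrCc1ccccc1
Why: SN2 O-alkylation of the carboxylate with bicarbonate as base benzylates only the acid, since KHCO3 does not deprotonate the phenols, and room temperature avoids decarboxylation.

Step 10
Reactants: 19 benzyl 2,4-dihydroxy-6-pentylbenzoate
Product: 20 benzyl 2-hydroxy-4-(methoxymethoxy)-6-pentylbenzoate
Conditions: MOMCl (1.05 equiv), iPr2NEt, CH2Cl2, 0 °C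
Reagents that add atoms: chloromethyl methyl ether, COCCl
Why: The C2 hydroxyl is tied up in a hydrogen bond to the ester carbonyl, so etherification with MOMCl and a hindered amine base should occur selectively at the free, more acidic C4 hydroxyl.

Step 11
Reactants: 20 benzyl 2-hydroxy-4-(methoxymethoxy)-6-pentylbenzoate
Product: 21 benzyl 2-methoxy-4-(methoxymethoxy)-6-pentylbenzoate
Conditions: MeI, K2CO3, DMF, rt to 40 °C
Reagents that add atoms: iodomethane, CI
Why: Williamson methylation of the remaining chelated phenol; the MOM ether and benzyl ester are base-stable.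

Step 12
Reactants: 21 benzyl 2-methoxy-4-(methoxymethoxy)-6-pentylbenzoate
Product: 22 benzyl 4-hydroxy-2-methoxy-6-pentylbenzoate
Conditions: 3 M aq. HCl, THF, 40 °C
Reagents that add atoms: none
Why: Acid-catalysed acetal hydrolysis removes the MOM group, while the di-ortho-substituted benzyl ester and the aryl methyl ether resist dilute acid.

Step 13
Reactants: 16 2,4-dimethoxy-6-[(2-pentyl-1,3-dioxolan-2-yl)methyl]benzoic acid; 22 benzyl 4-hydroxy-2-methoxy-6-pentylbenzoate
Product: 23 benzyl 4-({2,4-dimethoxy-6-[(2-pentyl-1,3-dioxolan-2-yl)methyl]benzoyl}oxy)-2-methoxy-6-pentylbenzoate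
Conditions: DCC, DMAP (cat.), CH2Cl2, 0 °C to rt
Reagents that add atoms: none
Why: In this Steglich esterification DCC activates the acid as the O-acylisourea and DMAP relays the acyl group to the phenol under neutral conditions that spare the dioxolane, which in turn keeps the side-chain carbonyl from lactonising onto the activated carboxyl.

Step 14
Reactants: 23 benzyl 4-({2,4-dimethoxy-6-[(2-pentyl-1,3-dioxolan-2-yl)methyl]benzoyl}oxy)-2-methoxy-6-pentylbenzoate
Product: 24 benzyl 4-{[2,4-dimethoxy-6-(2-oxoheptyl)benzoyl]oxy}-2-methoxy-6-pentylbenzoate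
Conditions: 1 M aq. HCl, THF, rt
Reagents that add atoms: water, O
Why: Acid-catalysed hydrolysis of the dioxolane unmasks the ketone, and the hindered aryl and benzyl esters are stable to dilute aqueous acid at room temperature.

Step 15
Reactants: 24 benzyl 4-{[2,4-dimethoxy-6-(2-oxoheptyl)benzoyl]oxy}-2-methoxy-6-pentylbenzoate
Product: 25 4-{[2,4-dimethoxy-6-(2-oxoheptyl)benzoyl]oxy}-2-methoxy-6-pentylbenzoic acid (target)
Conditions: H2 (1 atm), 10% Pd/C, EtOAc, rt
Reagents that add atoms: none
Why: Hydrogenolysis of the benzyl ester under neutral conditions releases the carboxylic acid without touching the depside ester, the dialkyl ketone or the aryl ethers.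

**Compound list**

1 | ethyl 3-oxooctanoate | CCCCCC(=O)CC(=O)OCC | starting material
2 | ethyl 2-(2-pentyl-1,3-dioxolan-2-yl)acetate | CCCCCC1(CC(=O)OCC)OCCO1 | intermediate
3 | N-methoxy-N-methyl-2-(2-pentyl-1,3-dioxolan-2-yl)acetamide | CCCCCC1(CC(=O)N(C)OC)OCCO1 | intermediate
4 | 2,2,6-trimethyl-4H-1,3-dioxin-4-one | CC1=CC(=O)OC(C)(C)O1 | starting material
5 | acetyl chloride | CC(=O)Cl | starting material
6 | lithium 2,2-dimethyl-6-methylidene-1,3-dioxin-4-olate (lithium dienolate of 4) | C=C1C=C(O[Li])OC(C)(C)O1 | intermediate (not isolated)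
7 | 2,2-dimethyl-6-(2-oxopropyl)-4H-1,3-dioxin-4-one | CC(=O)CC1=CC(=O)OC(C)(C)O1 | intermediate
8 | dilithium dianion of 7 (ketone enolate plus dioxinone dienolate) | C=C(O[Li])C=C1C=C(O[Li])OC(C)(C)O1 | intermediate (not isolated)
9 | 2,2-dimethyl-6-[2,4-dioxo-5-(2-pentyl-1,3-dioxolan-2-yl)pentyl]-4H-1,3-dioxin-4-one | CCCCCC1(CC(=O)CC(=O)CC2=CC(=O)OC(C)(C)O2)OCCO1 | intermediate
10 | benzyl alcohol | OCc1ccccc1 | starting material
11 | acylketene, 3,5,7-trioxo-8-(2-pentyl-1,3-dioxolan-2-yl)oct-1-en-1-one | O=C=CC(=O)CC(=O)CC(=O)CC1(CCCCC)OCCO1 | intermediate (not isolated)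
12 | benzyl 3,5,7-trioxo-8-(2-pentyl-1,3-dioxolan-2-yl)octanoate | O=C(OCc1ccccc1)CC(=O)CC(=O)CC(=O)CC1(CCCCC)OCCO1 | intermediate (not isolated)
13 | benzyl 2-hydroxy-4,6-dioxo-2-[(2-pentyl-1,3-dioxolan-2-yl)methyl]cyclohexane-1-carboxylate (stereoisomer mixture) | CCCCCC1(CC2(O)CC(=O)CC(=O)C2C(=O)OCc2ccccc2)OCCO1 | intermediate (not isolated)
14 | benzyl 2,4-dihydroxy-6-[(2-pentyl-1,3-dioxolan-2-yl)methyl]benzoate | CCCCCC1(Cc2cc(O)cc(O)c2C(=O)OCc2ccccc2)OCCO1 | intermediate
15 | benzyl 2,4-dimethoxy-6-[(2-pentyl-1,3-dioxolan-2-yl)methyl]benzoate | CCCCCC1(Cc2cc(OC)cc(OC)c2C(=O)OCc2ccccc2)OCCO1 | intermediate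
16 | 2,4-dimethoxy-6-[(2-pentyl-1,3-dioxolan-2-yl)methyl]benzoic acid | CCCCCC1(Cc2cc(OC)cc(OC)c2C(=O)O)OCCO1 | intermediate
17 | olivetol (5-pentylbenzene-1,3-diol) | CCCCCc1cc(O)cc(O)c1 | starting material
18 | 2,4-dihydroxy-6-pentylbenzoic acid | CCCCCc1cc(O)cc(O)c1C(=O)O | intermediate
19 | benzyl 2,4-dihydroxy-6-pentylbenzoate | CCCCCc1cc(O)cc(O)c1C(=O)OCc1ccccc1 | intermediate
20 | benzyl 2-hydroxy-4-(methoxymethoxy)-6-pentylbenzoate | CCCCCc1cc(OCOC)cc(O)c1C(=O)OCc1ccccc1 | intermediate
21 | benzyl 2-methoxy-4-(methoxymethoxy)-6-pentylbenzoate | CCCCCc1cc(OCOC)cc(OC)c1C(=O)OCc1ccccc1 | intermediate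
22 | benzyl 4-hydroxy-2-methoxy-6-pentylbenzoate | CCCCCc1cc(O)cc(OC)c1C(=O)OCc1ccccc1 | intermediate
23 | benzyl 4-({2,4-dimethoxy-6-[(2-pentyl-1,3-dioxolan-2-yl)methyl]benzoyl}oxy)-2-methoxy-6-pentylbenzoate | CCCCCC1(Cc2cc(OC)cc(OC)c2C(=O)Oc2cc(CCCCC)c(C(=O)OCc3ccccc3)c(OC)c2)OCCO1 | intermediate
24 | benzyl 4-{[2,4-dimethoxy-6-(2-oxoheptyl)benzoyl]oxy}-2-methoxy-6-pentylbenzoate | CCCCCC(=O)Cc1cc(OC)cc(OC)c1C(=O)Oc1cc(CCCCC)c(C(=O)OCc2ccccc2)c(OC)c1 | intermediate
25 | 4-{[2,4-dimethoxy-6-(2-oxoheptyl)benzoyl]oxy}-2-methoxy-6-pentylbenzoic acid | CCCCCC(=O)Cc1cc(OC)cc(OC)c1C(=O)Oc1cc(CCCCC)c(C(=O)O)c(OC)c1 | target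

**Step count**

Total: 15 steps. Longest linear sequence: 9 steps (steps 1, 2, 4, 5, 6, 7, 13, 14, 15).

**Steps most likely to fail**

Step 5. The chain may misfold: the C5 enol oxygen can capture the ketene to give a 4-hydroxy-2-pyranone, a Claisen closure can compete with the aldol, and the dioxolane may be lost if dehydration of the aldol adduct needs stronger acid. The fallback keeps the dioxinone ring during aromatisation, so no ketene is present when ring A closes. It sets out from 9: triethylamine in CH2Cl2 at room temperature should promote aldol closure of the dioxinone dienolate carbon onto the C7 ketone and dehydration, giving 7-hydroxy-2,2-dimethyl-5-[(2-pentyl-1,3-dioxolan-2-yl)methyl]-4H-1,3-benzodioxin-4-one F1. Ring-opening transesterification of this acetonide with sodium benzyloxide (NaH, BnOH, THF) should then release acetone and return to the route at 14.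

Step 4. The dianion may deprotonate the Weinreb amide at its α-carbon instead of adding to it, which would also open the dioxolane by β-elimination, and conversion may stall through proton transfer. The fallback replaces the acylation by an aldol addition and an oxidation. It sets out from 3, which is reduced with LiAlH4 in THF at −78 °C to 2-(2-pentyl-1,3-dioxolan-2-yl)acetaldehyde F2. Addition of F2 to dianion 8 at −78 °C should give racemic 6-[4-hydroxy-2-oxo-5-(2-pentyl-1,3-dioxolan-2-yl)pentyl]-2,2-dimethyl-4H-1,3-dioxin-4-one F3. Oxidation with Dess–Martin periodinane buffered with NaHCO3 in CH2Cl2 returns to the route at 9.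

Step 13. Acyl transfer at the di-ortho-substituted carboxyl may be slow, so that the O-acylisourea rearranges to the N-acylurea, and the neighbouring dioxolane oxygen may attack the activated carboxyl. The fallback forms the depside ester before ring A exists. It sets out from 9 and 22: heating them in toluene at 110 °C should trap acylketene 11 with the phenol to give benzyl 2-methoxy-6-pentyl-4-{[3,5,7-trioxo-8-(2-pentyl-1,3-dioxolan-2-yl)octanoyl]oxy}benzoate F4. Aldol aromatisation with Cs2CO3 in THF followed by AcOH should give benzyl 4-({2,4-dihydroxy-6-[(2-pentyl-1,3-dioxolan-2-yl)methyl]benzoyl}oxy)-2-methoxy-6-pentylbenzoate F5. Methylation of both ring A phenols with MeI and K2CO3 in DMF returns to the route at 23.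

**Further compounds**

F1 | step 5 | 7-hydroxy-2,2-dimethyl-5-[(2-pentyl-1,3-dioxolan-2-yl)methyl]-4H-1,3-benzodioxin-4-one | CCCCCC1(Cc2cc(O)cc3OC(C)(C)OC(=O)c23)OCCO1
F2 | step 4 | 2-(2-pentyl-1,3-dioxolan-2-yl)acetaldehyde | CCCCCC1(CC=O)OCCO1
F3 | step 4 | 6-[4-hydroxy-2-oxo-5-(2-pentyl-1,3-dioxolan-2-yl)pentyl]-2,2-dimethyl-4H-1,3-dioxin-4-one (racemate) | CCCCCC1(CC(O)CC(=O)CC2=CC(=O)OC(C)(C)O2)OCCO1
F4 | step 13 | benzyl 2-methoxy-6-pentyl-4-{[3,5,7-trioxo-8-(2-pentyl-1,3-dioxolan-2-yl)octanoyl]oxy}benzoate | CCCCCC1(CC(=O)CC(=O)CC(=O)CC(=O)Oc2cc(CCCCC)c(C(=O)OCc3ccccc3)c(OC)c2)OCCO1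
F5 | step 13 | benzyl 4-({2,4-dihydroxy-6-[(2-pentyl-1,3-dioxolan-2-yl)methyl]benzoyl}oxy)-2-methoxy-6-pentylbenzoate | CCCCCC1(Cc2cc(O)cc(O)c2C(=O)Oc2cc(CCCCC)c(C(=O)OCc3ccccc3)c(OC)c2)OCCO1
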